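**Retrosynthetic overview**
- Target ⇐ H2/Pd (saturates one bridge C=C, removes O-benzyl) ⇐ macrocyclic E-stilbene benzyl ether.
- Macrocycle ⇐ one operation: intramolecular Diels–Alder of a tethered aryl ethynyl ether onto a 5-alkyl-2-pyranone, then loss of CO2. This builds ring D (the para-phenylene), its diaryl ether bond and the 18-membered ring together.
- Open precursor ⇐ E-selective Wittig union of a ring A/ring B phosphonium salt carrying the pyranone with a ring C aldehyde carrying the ethynyl ether.
- Phosphonium fragment ⇐ SNAr diaryl ether, methylenation, hydroboration/B-alkyl Suzuki with 5-bromo-2-pyranone. Aldehyde fragment ⇐ 4-(benzyloxy)-3-hydroxybenzaldehyde, trichloroethylene, then n-BuLi.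
- Ring order: rings A, B and C are bought; ring D and the macrocycle are formed last, in the same step.

Assumption: the target has no stereocentre or other stable stereogenic element, so it is one achiral compound and no enantiocontrol is needed.

**Route**

Step 1
Reactants: 1 2-fluoro-3-methoxybenzaldehyde; 2 3-(hydroxymethyl)phenol
Product: 3 2-[3-(hydroxymethyl)phenoxy]-3-methoxybenzaldehyde
Conditions: K2CO3, DMF, 110 °C
Reagents that add atoms: none
Why: SNAr (addition–elimination) of the phenoxide at the fluorine-bearing carbon activated by the ortho formyl group, while the benzylic alcohol is not deprotonated by carbonate and stays free; no stereocentre is formed.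

Step 2
Reactants: 3 2-[3-(hydroxymethyl)phenoxy]-3-methoxybenzaldehyde
Product: 4 [3-(2-ethenyl-6-methoxyphenoxy)phenyl]methanol
Conditions: Ph3PCH3Br (2.5 equiv), KOtBu (2.4 equiv), THF, 0 °C → rt
Reagents that add atoms: methyltriphenylphosphonium bromide, C[P+](c1ccccc1)(c1ccccc1)c1ccccc1.[Br-]
Why: Wittig methylenation of the aryl aldehyde, with excess ylide covering the acidic hydroxyl proton; no stereocentre is formed.

Step 3
Reactants: 4 [3-(2-ethenyl-6-methoxyphenoxy)phenyl]methanol; 5 5-bromo-2H-pyran-2-one
Product: 7 5-{2-[2-(3-(hydroxymethyl)phenoxy)-3-methoxyphenyl]ethyl}-2H-pyran-2-one, via alkylborane 6 (not isolated)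
Conditions: 9-BBN (2.4 equiv), THF, 0 °C → rt; then 5, PdCl2(dppf) (5 mol %), AsPh3, Cs2CO3, DMF–H2O, rt → 45 °C
Reagents that add atoms: none
Why: anti-Markovnikov hydroboration of the styrene followed by B-alkyl Suzuki–Miyaura coupling at the C5–Br bond of the pyranone under mild carbonate base, the O–B ester of the benzylic alcohol being hydrolysed on work-up; no stereocentre is formed.

Step 4
Reactants: 7 5-{2-[2-(3-(hydroxymethyl)phenoxy)-3-methoxyphenyl]ethyl}-2H-pyran-2-one
Product: 8 tributyl{3-[2-methoxy-6-(2-(2-oxo-2H-pyran-5-yl)ethyl)phenoxy]benzyl}phosphonium bromide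
Conditions: n-Bu3P·HBr (1.2 equiv, prepared beforehand), MeCN, 80 °C
Reagents that add atoms: tributylphosphonium bromide (tri-n-butylphosphine hydrobromide), CCCC[PH+](CCCC)CCCC.[Br-]
Why: one-pot conversion of a benzylic alcohol into a benzylphosphonium salt (HBr activation to the benzylic bromide, then quaternisation of the phosphine), tolerated by the acid-stable pyranone; no stereocentre is formed.

Step 5
Reactants: 9 4-(benzyloxy)-3-hydroxybenzaldehyde; 10 trichloroethylene
Product: 11 4-(benzyloxy)-3-{[(E)-1,2-dichloroethenyl]oxy}benzaldehyde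
Conditions: K2CO3, DMF, 70 °C
Reagents that add atoms: none
Why: base-mediated O-vinylation in which carbonate generates dichloroacetylene from trichloroethylene and the phenoxide adds anti across it, giving the E-1,2-dichlorovinyl ether; the aldehyde is untouched.

Step 6
Reactants: 11 4-(benzyloxy)-3-{[(E)-1,2-dichloroethenyl]oxy}benzaldehyde
Product: 14 4-(benzyloxy)-3-(ethynyloxy)benzaldehyde, via lithium morpholino alkoxide 12 (not isolated), via lithium alkynyl ether 13 (not isolated)
Conditions: LiN(CH2CH2)2O (lithium morpholide, from morpholine and n-BuLi, 1.1 equiv), THF, −78 °C; n-BuLi (2.2 equiv), −78 → −40 °C; H2O, −78 °C → rt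
Reagents that add atoms: none
Why: in situ protection of the aldehyde as a lithium α-amino alkoxide (Comins-type), then deprotonation, chloride elimination and lithium–chlorine exchange turn the dichlorovinyl ether into the lithium alkynyl ether (Greene-type ynol ether synthesis), and the aqueous quench returns both the terminal alkyne and the aldehyde.

Step 7
Reactants: 8 tributyl{3-[2-methoxy-6-(2-(2-oxo-2H-pyran-5-yl)ethyl)phenoxy]benzyl}phosphonium bromide; 14 4-(benzyloxy)-3-(ethynyloxy)benzaldehyde
Product: 16 5-{2-[2-(3-{(E)-2-[4-(benzyloxy)-3-(ethynyloxy)phenyl]ethenyl}phenoxy)-3-methoxyphenyl]ethyl}-2H-pyran-2-one, via benzylidene phosphorane 15 (not isolated)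
Conditions: KN(SiMe3)2 (1.0 equiv), THF, −78 °C; then 14, −78 °C → rt
Reagents that add atoms: none
Why: Wittig olefination with a semi-stabilised benzylidene trialkylphosphorane, a class that gives E-stilbenes with high selectivity, using a non-nucleophilic base that spares the pyranone and an ylide too weakly basic to deprotonate the ethynyl ether; the E geometry set here is removed again in step 9.

Step 8
Reactants: 16 5-{2-[2-(3-{(E)-2-[4-(benzyloxy)-3-(ethynyloxy)phenyl]ethenyl}phenoxy)-3-methoxyphenyl]ethyl}-2H-pyran-2-one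
Product: 18 macrocyclic E-stilbene benzyl ether (the target skeleton with an E double bond in the bridge between ring B and ring C and the ring C hydroxyl as its benzyl ether), via bridged lactone cycloadduct 17 (not isolated)
Conditions: o-C6H4Cl2 (0.001 M), BHT (0.2 equiv), 170 °C, 36 h, argon
Reagents that add atoms: none
Why: Proposed new method: the electron-rich aryl ethynyl ether and the electron-poor 2-pyranone diene are matched for an inverse-electron-demand intramolecular [4+2] cycloaddition in which the nucleophilic terminal alkyne carbon bonds to C6 of the pyranone and the oxygen-bearing carbon to C3, so that after cycloreversion of 17 with loss of CO2 the new benzene ring (ring D) carries the aryloxy group para to the C5 ethylene tether, and because diene and dienophile sit at the two ends of the chain the same event closes the 18-membered ring, with high dilution suppressing intermolecular reaction; the closest known reaction type is the 2-pyranone–alkyne Diels–Alder/retro-Diels–Alder benzannulation, known with ynamines and ketene acetals (para-selective for 5-substituted pyranones) and, in macrocyclising form, for cyclophane synthesis; no stereocentre remains after CO2 loss.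

Step 9
Reactants: 18 macrocyclic E-stilbene benzyl ether
Product: 19 target, CNP0309263.0
Conditions: H2 (1 atm), 10% Pd/C, EtOAc–MeOH, rt
Reagents that add atoms: none
Why: heterogeneous catalytic hydrogenation saturates the stilbene double bond and hydrogenolyses the benzyl ether in the same operation, while the methyl ether and both diaryl ethers are inert; no stereocentre is formed.

**Compound list**

1 | 2-fluoro-3-methoxybenzaldehyde | COc1cccc(C=O)c1F | starting material
2 | 3-(hydroxymethyl)phenol | OCc1cccc(O)c1 | starting material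
3 | 2-[3-(hydroxymethyl)phenoxy]-3-methoxybenzaldehyde | COc1cccc(C=O)c1Oc1cccc(CO)c1 | intermediate
4 | [3-(2-ethenyl-6-methoxyphenoxy)phenyl]methanol | COc1cccc(C=C)c1Oc1cccc(CO)c1 | intermediate
5 | 5-bromo-2H-pyran-2-one | O=C1C=CC(Br)=CO1 | starting material
6 | B-alkyl-9-BBN adduct of 4 with the benzylic oxygen as its 9-BBN borinate | COc1cccc(CCB2C3CCCC2CCC3)c1Oc1cccc(COB2C3CCCC2CCC3)c1 | intermediate
7 | 5-{2-[2-(3-(hydroxymethyl)phenoxy)-3-methoxyphenyl]ethyl}-2H-pyran-2-one | COc1cccc(CCC2=COC(=O)C=C2)c1Oc1cccc(CO)c1 | intermediate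
8 | tributyl{3-[2-methoxy-6-(2-(2-oxo-2H-pyran-5-yl)ethyl)phenoxy]benzyl}phosphonium bromide | COc1cccc(CCC2=COC(=O)C=C2)c1Oc1cccc(C[P+](CCCC)(CCCC)CCCC)c1.[Br-] | intermediate
9 | 4-(benzyloxy)-3-hydroxybenzaldehyde | O=Cc1ccc(OCc2ccccc2)c(O)c1 | starting material
10 | trichloroethylene | ClC=C(Cl)Cl | starting material
11 | 4-(benzyloxy)-3-{[(E)-1,2-dichloroethenyl]oxy}benzaldehyde | O=Cc1ccc(OCc2ccccc2)c(O/C(Cl)=C\Cl)c1 | intermediate
12 | lithium [4-(benzyloxy)-3-{[(E)-1,2-dichloroethenyl]oxy}phenyl](morpholin-4-yl)methanolate, racemic | [Li+].[O-]C(N1CCOCC1)c1ccc(OCc2ccccc2)c(O/C(Cl)=C\Cl)c1 | intermediate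
13 | dilithium salt: [4-(benzyloxy)-3-(lithioethynyloxy)phenyl](morpholin-4-yl)methanolate, racemic | [Li+].[Li+].[O-]C(N1CCOCC1)c1ccc(OCc2ccccc2)c(OC#[C-])c1 | intermediate
14 | 4-(benzyloxy)-3-(ethynyloxy)benzaldehyde | O=Cc1ccc(OCc2ccccc2)c(OC#C)c1 | intermediate
15 | tributyl{3-[2-methoxy-6-(2-(2-oxo-2H-pyran-5-yl)ethyl)phenoxy]benzylidene}phosphorane | COc1cccc(CCC2=COC(=O)C=C2)c1Oc1cccc(C=P(CCCC)(CCCC)CCCC)c1 | intermediate
16 | 5-{2-[2-(3-{(E)-2-[4-(benzyloxy)-3-(ethynyloxy)phenyl]ethenyl}phenoxy)-3-methoxyphenyl]ethyl}-2H-pyran-2-one | COc1cccc(CCC2=COC(=O)C=C2)c1Oc1cccc(/C=C/c2ccc(OCc3ccccc3)c(OC#C)c2)c1 | intermediate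
17 | bridged lactone cycloadduct (2-oxabicyclo[2.2.2]octa-5,7-dien-3-one unit spanning the macrocycle, aryloxy on the new alkene carbon next to the lactone carbonyl bridgehead, ethylene tether on the other alkene), racemic, bridgeheads necessarily cis | COc1cccc2c1Oc1cccc(c1)/C=C/c1ccc(OCc3ccccc3)c(c1)OC1=CC3OC(=O)C1C=C3CC2 | intermediate
18 | macrocyclic E-stilbene benzyl ether (O-benzyl, B–C bridge didehydro form of the target) | COc1cccc2c1Oc1cccc(c1)/C=C/c1ccc(OCc3ccccc3)c(c1)Oc1ccc(cc1)CC2 | intermediate
19 | CNP0309263.0 (achiral) | COc1cccc2c1Oc1cccc(c1)CCc1ccc(O)c(c1)Oc1ccc(cc1)CC2 | target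

**Totals and risks**

Total step count: 9. Longest linear sequence: 7 steps (steps 1, 2, 3, 4, 7, 8, 9); steps 5 and 6 form the second branch.

Steps most likely to fail:

1. Step 8. The 5-alkylpyranone carries no activating group, the terminal aryl ethynyl ether may not survive 170 °C for the time needed, and the ring closure is entropically costly. The fallback sets out from 7 and 14 and runs the same cycloaddition intermolecularly at high concentration (toluene, 1 M, 120–130 °C). This gives the bridged lactone cycloadduct F1, which loses CO2 to the open-chain diaryl ether aldehyde alcohol F2. Treatment with n-Bu3P·HBr (MeCN, 80 °C) gives the tributylphosphonium bromide F3. Slow addition of F3 to KOtBu in THF–CH2Cl2 at high dilution closes the 18-membered ring by intramolecular Wittig reaction and comes back to the route at 18. Any Z isomer of 18 F4 formed alongside goes through step 9 with 18 to the same 19.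

2. Step 6. The masked aldehyde may still be attacked or ortho-lithiated by n-BuLi, and the ethynyl ether aldehyde is sensitive to acid on work-up. The fallback sets out from 11 and changes the oxidation level instead of masking: NaBH4 (MeOH, 0 °C) gives the dichlorovinyl ether benzylic alcohol F5. Then n-BuLi (3.3 equiv, THF, −78 → −40 °C, H2O quench) gives the ethynyl ether benzylic alcohol F6. MnO2 (CH2Cl2, rt) oxidises the benzylic alcohol and comes back to the route at 14.

3. Step 4. Heating a nucleophilic phosphine salt and HBr with the Michael-acceptor pyranone may open or add to the lactone. The fallback sets out from 7 and separates activation from quaternisation: CBr4 and PPh3 (CH2Cl2, 0 °C) give the benzylic bromide F7. n-Bu3P (MeCN, rt) then displaces bromide and comes back to the route at 8.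

**Further compounds**

F1 | step 8 | intermolecular bridged lactone cycloadduct of 7 and 14 (racemic) | COc1cccc(CCC2=CC3C(Oc4cc(C=O)ccc4OCc4ccccc4)=CC2OC3=O)c1Oc1cccc(CO)c1
F2 | step 8 | 4-(benzyloxy)-3-{4-[2-(2-(3-(hydroxymethyl)phenoxy)-3-methoxyphenyl)ethyl]phenoxy}benzaldehyde | COc1cccc(CCc2ccc(Oc3cc(C=O)ccc3OCc3ccccc3)cc2)c1Oc1cccc(CO)c1
F3 | step 8 | tributyl{3-[2-(2-{4-[2-(benzyloxy)-5-formylphenoxy]phenyl}ethyl)-6-methoxyphenoxy]benzyl}phosphonium bromide | COc1cccc(CCc2ccc(Oc3cc(C=O)ccc3OCc3ccccc3)cc2)c1Oc1cccc(C[P+](CCCC)(CCCC)CCCC)c1.[Br-]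
F4 | step 8 | Z isomer of 18 | COc1cccc2c1Oc1cccc(c1)/C=C\c1ccc(OCc3ccccc3)c(c1)Oc1ccc(cc1)CC2
F5 | step 6 | [4-(benzyloxy)-3-{[(E)-1,2-dichloroethenyl]oxy}phenyl]methanol | OCc1ccc(OCc2ccccc2)c(O/C(Cl)=C\Cl)c1
F6 | step 6 | [4-(benzyloxy)-3-(ethynyloxy)phenyl]methanol | OCc1ccc(OCc2ccccc2)c(OC#C)c1
F7 | step 4 | 5-{2-[2-(3-(bromomethyl)phenoxy)-3-methoxyphenyl]ethyl}-2H-pyran-2-one | COc1cccc(CCC2=COC(=O)C=C2)c1Oc1cccc(CBr)c1
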